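The constants used here come from no measurement, and the outcome is calculated.

- I began with the leftover: the coupling partner was charged at 0.125 M against 0.050 M of substrate, the limiting reagent, so full conversion leaves 0.0750 M of coupling partner.

all flasks: time 3.0 h
- alpha: substrate 0.050 M (fed, over 2.0 h); coupling partner 2.50 equiv; all else is in the flask from the start; the feed brings no volume worth counting
- gamma: substrate 0.050 M; coupling partner 2.50 equiv (fed, over 2.0 h); all else is in the flask from the start; the feed brings no volume worth counting
- zeta: substrate 0.050 M; coupling partner 2.50 equiv; everything together at the start

    substrate + coupling partner → product, rate k1*[substrate]^1.5*[coupling partner]^0.5 (k1 = 0.0037 M⁻¹ s⁻¹)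

1. which flask leads in amount of product, in percent of the substrate charged ("all alike" within 1.5 percentage points) (alpha / gamma / zeta / all alike)
2. how much product is there at the end, in percent of the substrate charged: alpha
3. how much product is there at the end, in percent of the substrate charged: gamma
4. how much product is there at the end, in percent of the substrate charged: zeta

- I counted in the substrate lifetime, the reciprocal of k1 times the square root of substrate and coupling partner at their charged concentrations, which is 0.950 h.
- This lifetime was the first rung of my ladder, and the 2.0 h feed in alpha and gamma was the next, longer by a factor of 2.11, so in those flasks reagent was still arriving after one lifetime.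
- The top rung was the 3.0 h run, which held 3.16 lifetimes.
- For n lifetimes at constant coupling partner, the integrated law leaves a substrate share of 1/(1 + n/2) squared.
- For zeta this gave 85.0% product, and with the coupling partner held at its leftover it gave 79.8%, so I took that range for zeta.
- In alpha, the average substrate arrived at the midpoint of the feed and had 2.00 h in the flask, or 2.11 lifetimes, so the same two reckonings gave 76.3% and 69.7%.
- I put no figure on gamma.
- The forecast gave 69.6% for alpha, 76.4% for gamma and 82.3% for zeta, with zeta leading, on the ground that “feeding either reagent loses reaction time at low concentration and all-at-start wins”.
- The flasks gave 69.3% in alpha, 76.4% in gamma and 82.3% in zeta, so zeta led, inside my range , while alpha fell just below my lower figure. Over the first 2.0 h, alpha held on average 0.0174 M of substrate and 0.117 M of coupling partner, which makes the lifetime 1.66 h, longer than the 0.950 h at the charge. The neighbour of alpha with 0.020 M of substrate and the same equivalents has a lifetime of 2.37 h, so its 3.0 h held 1.27 lifetimes, and it ended with 45.1% product beside 54.9% substrate.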